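I read this flask at 12 min, so I count how many lifetimes of its product-helped step fit before that reading.

substrate 0.50 mM; reagent 5.00 equiv; time 12 min

    substrate + reagent + product → 2 product (k1 = 43300 /M²/s)
    substrate + reagent → product (k2 = 0.540 /M/s)
    2 substrate → homo dimer (k3 = 2.78 /M/s)

* why nothing more happens at 12 min, or that something still does (it is still moving / the reagent has run out first / all of the substrate has reacted / forward and back rates have come level)
* part of the substrate gone at 12 min
* the product standing at 12 min, as a percentage of the substrate charged

- percent here means substrate units held: one homo dimer counts as two
- a step written with two of one species runs at k times the square of its concentration and takes two of it each time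
- the reaction counts as stopped when no species that holds the substrate changes by six tenths of a point or more over the second half of the time
- run time (flask): 12 min

In the first instants no product stands, so the product-helped step (autocatalysis) is idle. The plain step makes product, and the dimer step takes substrate with a lifetime of 6.00 min at the charge. Each turn of the two product-making steps takes one reagent, so they can use at most 20.0 % of its charge, and I hold reagent constant (pseudo-first-order).

The plain step then acts like a standing seed of product, a fraction 2.49 % of the charge. In the middle, the helped step multiplies that seed e-fold every 0.308 min, and with the dimer step set aside I reckon product at half of the charge after 1.14 min. I call this the ignition time: the helped lifetime times the logarithm of charge over seed.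

Dividing the dimer step's pace by the product's and summing gives a loss of ignition time less one helped lifetime, over the dimer lifetime. That is 13.8 % of the substrate, so I expect 86.2 % product.

At the end, the reading comes at ten times the ignition time, which leaves 35.3 helped lifetimes, each reckoned at the charge, for the remainder. I therefore commit to >99.9 % gone and a flask at rest.

The forecast says all of the substrate has reacted, with 100 % gone and 87 % product. Its ground is this: “The only real loss is dimerisation during the slow early induction period”.

The flask gives all of the substrate has reacted, with 100 % gone and 86.7 % product. At 1.20 min, close to the ignition time of 1.14 min, this flask holds substrate 44.0 %, product 43.7 % and homo dimer 12.4 %; at 1.25 min the helped step's half-life for substrate is 0.51 min, shorter than the plain step's 9.4 min. By 6.00 min substrate stands at 0 %, product at 86.7 % and reagent at 82.7 % of its charge, and the product reading is the same at 12.0 min.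

With 0.12 mM of substrate at the same equivalents, the helped lifetime becomes 5.35 min, the seed 10.4 % and the ignition time 12.1 min. That is about the reading time, so this neighbour should be caught in mid-run. It holds substrate 40.4 %, product 35.8 % and homo dimer 23.8 % at 12.0 min.

(The numbers are made up; the flask was simulated.)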